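**Assumptions (one line each)**
- Commercial (R)-rosmarinic acid (the (E)-caffeate ester of (R)-danshensu) is an acceptable cheap chiral starting material.
- Rabdosiin is the formal dehydro-dimer of rosmarinic acid (2 × C18H16O8 − 2H = C36H30O16), and the SMILES has a trans-1,2 relationship (checked from the chirality tags).

**Retrosynthetic overview**
1. Rabdosiin is disconnected at the C8–C8′ bond and at the C6–C7′ aryl–benzylic bond of the dihydronaphthalene. This gives two molecules of rosmarinic acid, so the single new ring is formed in the key step.
2. The key step is an anodic phenolic oxidative dimerisation. C8–C8′ radical coupling gives a transient bis(quinone methide). One quinone methide tautomerises to the C7=C8 alkene, and the resulting catechol ring closes onto the other quinone methide by intramolecular Friedel–Crafts-type cyclisation. The aryl dihydronaphthalene forms at this stage.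
3. Both danshensu stereocentres are carried unchanged from the starting material. The C1/C2 centres form in the coupling and cyclisation under control of those centres. No protecting groups are used.

## Route

**Step 1**
Reactants: **1**, (R)-rosmarinic acid, (2R)-2-{[(2E)-3-(3,4-dihydroxyphenyl)prop-2-enoyl]oxy}-3-(3,4-dihydroxyphenyl)propanoic acid (2 equiv, i.e. both partners are 1)
Product: **2**, rabdosiin
Conditions: Undivided cell, carbon-felt anode, Pt cathode, constant current (≈1 mA cm⁻²), 0.05 M **1**, 0.1 M nBu4NBF4, HFIP/MeCN 1:4, N2, 25 °C, 1.0 F mol⁻¹ of **1**. Then concentrate and purify by reverse-phase preparative HPLC (C18, MeCN/H2O with 0.1% HCOOH).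
Reagents that add atoms: none (electrons are the oxidant; HFIP, MeCN and nBu4NBF4 are solvent and electrolyte and are not incorporated; the cathode releases H2).
Why: Anodic one-electron oxidation of the caffeate catechol gives a phenoxyl/semiquinone radical with spin density at C8, and 8–8′ radical coupling followed by cyclisation gives the 1-aryl-1,2-dihydronaphthalene. Cyclisation onto the quinone methide via the ring carbon para to the 3-OH gives the 6,7-dihydroxy pattern. Trans-1,2 is the product of the ring closure (pseudo-diaxial aryl and ester). The absolute sense of C1/C2 comes only from the two (R)-lactate ester centres, which make the two trans-core enantiomeric pathways diastereomeric. I expect modest selectivity, so the desired diastereomer is separated from its (1,2)-epimer by HPLC.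
Proposed new method: Mechanistically this is a phenol-type oxidative coupling in which HFIP stabilises the phenoxyl radicals and quinone methide cations, so the cyclisation outcompetes water or alcohol capture. Operating at about 1 F mol⁻¹ with the carboxylic acids kept protonated avoids over-oxidation to o-quinones and Kolbe-type decarboxylation. The closest known reactions are the Ag2O-, Mn(III)-, Fe(III)- and peroxidase-mediated 8–8′ oxidative dimerisation of caffeate esters to aryl dihydronaphthalene lignans, and anodic phenol coupling in HFIP. Unprotected, polyhydroxylated rosmarinic acid has not been shown to undergo this reaction electrochemically.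

**Checks**
- **Structure match:** The product has a 1-aryl-1,2-dihydronaphthalene with C3=C4, 6,7-(OH)2 on the fused ring, a 3,4-dihydroxyphenyl at C1, two carboxylate esters at C2 and C3 bearing (R)-danshensu, and trans C1/C2. This matches the target SMILES.
- **Atom balance:** 2 C18H16O8 − 2 H⁺ − 2 e⁻ gives C36H30O16, which equals the formula counted from the target SMILES.
- **Functional groups:** The free catechols, acids and esters are the substrate's own groups. The danshensu α-stereocentres are not acidic enough to epimerise under the acidic, non-basic conditions.
- **Stereocentres:** The (R)-danshensu centres are untouched. C1 and C2 are set once, in the coupling and cyclisation, and are not touched afterwards.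

## Compound list
| No. | Name | SMILES | Role |
|---|---|---|---|
| 1 | (R)-Rosmarinic acid | O=C(/C=C/c1ccc(O)c(O)c1)O[C@H](Cc1ccc(O)c(O)c1)C(=O)O | starting material |
| 2 | Rabdosiin | O=C(O[C@H](Cc1ccc(O)c(O)c1)C(=O)O)C1=Cc2cc(O)c(O)cc2[C@@H](c2ccc(O)c(O)c2)[C@@H]1C(=O)O[C@H](Cc1ccc(O)c(O)c1)C(=O)O | target |

**Total step count:** 1
**Longest linear sequence:** 1

**Three most likely failure points** (the route has a single step, so these are three failure modes within Step 1)
1. **The proposed new electrochemical coupling itself.** Over-oxidation to o-quinones, 8–O–4′ or benzodioxane coupling, or oligomerisation would compete with the 8–8′ coupling and cyclisation. Fallback (known chemistry): abandon the anode and dimerise **1** by biomimetic chemical or enzymatic oxidation, either HRP/H2O2 in aqueous acetone/buffer or Ag2O.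
2. **Low diastereoselectivity at C1/C2**, giving a near 1:1 mixture of the two trans diastereomers. Fallback: peracetylate the crude mixture, separate the diastereomers on silica gel, and deacetylate mildly with hydrazine acetate. This adds two steps but avoids separating free polyphenolic acids.
3. **Isolation of a highly polar, oxidation-prone tetra-catechol diacid in usable purity.** Fallback: switch to a convergent protected route. Build the 1-aryl-dihydronaphthalene-2,3-dicarboxylic core from benzyl-protected caffeate by known oxidative coupling, esterify with benzyl-protected (R)-danshensu benzyl ester, and remove the benzyls by hydrogenolysis or BCl3.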